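## Structural features

The target 19 is a melampolide-type germacranolide: a cyclodeca-1(10),4-diene ring (C1 to C10) trans-fused across C6–C7 to an α-methyl-γ-butyrolactone (oxygen on C6, C11 on C7, C12 carbonyl, C13 methyl). Both ring alkenes are trisubstituted and of opposite geometry, Z at C1=C10 (methyl C14 on C10) and E at C4=C5 (methyl C15 on C4). C6, C7 and C11 are contiguous stereocentres (6S,7S,11R), whereas the acetoxy carbons C3 (S) and C9 (S) are allylic and separated from the others by sp2 or methylene carbons. The C11 methyl is cis to the C7–C8 bond, the less stable lactone epimer, so strong base must be avoided once it is set; the 1,5-diene is prone to Cope rearrangement and transannular cyclisation, and both allylic acetates can ionise. The real difficulty is the strained medium ring with two geometrically defined trisubstituted alkenes and two remote carbinol centres that no neighbouring stereocentre controls directly. The key step exploits the 1,5-diene C10=C1–C2–C3–C4=C5: it is the cycloreversion product of a bicyclo[2.2.0]hexane (C1, C2, C3, C4, C5, C10) fused through C5–C10 to the ring C5–C6–C7–C8–C9–C10, and a C9 carbonyl turns that ring into a photoactive 2-methylcyclohexenone.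

## Logic of the disconnections

19 to 17 (through 18): the C9–O acetyl bond and then the C9–H bond are cut. C9 is taken back to a ketone because the carbonyl is the chromophore needed earlier and because its conjugation with C1=C10 stabilises 17 against Cope rearrangement. The gain is that only one remote stereocentre is left for the end. The demand is a 1,2-selective, face-selective hydride delivery to a flexible Z-enone, which is put under reagent control.

17 to 16: the π bonds C1=C10 and C4=C5 are traded for the σ bonds C1–C4 and C5–C10. This converts the ten-membered ring and both alkene geometries into a rigid cage whose configuration can be set by cycloaddition. The gain is the removal of the medium ring. The demand is that the diyl cleaves C5–C10 and not C2–C3, that it reacts through one chair, and that the cage sits on the α face of the six-membered ring (see remarks).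

16 to 14 (through 15): the acetyl C–O bond and the C3–H bond are cut. On the α-face cage the 3S oxygen is endo, which cycloaddition anti to an oxygen substituent cannot give, so C3 is taken back to a ketone and set on the cage by convex-face hydride attack. The gain is that the cyclobutene partner needs no defined configuration. The demand is chemoselective reduction of the strained ketone beside the C9 ketone and the lactone.

14 to 9 and 12 (through 13): after removing the C3 stereocentre by oxidation, the bonds C4–C5 and C1–C10 are cut as a [2+2] photocycloaddition. The gain is the split into a bicyclic enone carrying C6, C7 and C11 and a five-carbon partner. The demand is head-to-tail orientation, α-face attack and cis-anti-cis ring fusion.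

12 to 10 (through 11): the C3–O bond is cut at the ring methylene next to the methyl-bearing alkene carbon, and the alkene is moved to the exocyclic position. The gain is a commercial C5 hydrocarbon. The demand is allylic oxidation at CH2 in preference to CH3.

9 to 7 (through 8): the lactone acyl–oxygen bond and the C6–O bond are cut. C6 is the γ position of the enone, reachable through the through-conjugated dienol acetate. The gain is a monocyclic enone ester. The demand is oxygen delivery anti to the C7 side chain and attack at the diene terminus.

7 to 4 (through 6 and 5): the enol acetate and methyl ester are removed and the C11–H bond is cut to the 2-substituted acrylic acid. C11 is set by catalyst-controlled hydrogenation because protonation of a lactone enolate would be ambiguous in face and incompatible with the ketone. The demand is high catalyst control next to the C7 stereocentre.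

4 to 1 (through 3 and 2): C12 is taken down from acid to aldehyde to allylic chloride to the isopropenyl methyl. C7 comes unchanged from the chiral pool. The demand is functionalisation of the isopropenyl group without touching the enone.

## Other disconnections considered

Alternative 1: The cut is the ring bond C6–C7, with the old bond C4–C9 given up in the forward sense. The forward key step is an anionic oxy-Cope rearrangement (KH, 18-crown-6): the C9 alkoxide drives a [3,3] shift that breaks C4–C9 and makes C6–C7, and protonation of the C9 enolate gives the ten-membered enone A1 (C6 PMB ether, C3 TBS ether, silyloxypropyl arm on C7).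
- In its favour: it runs at or below room temperature, where the chosen plan needs several hundred degrees, and is the better plan on thermal load. The Z-C1=C10 bond is inherited from a six-membered ring and cannot be wrong, which is also better than the chosen plan, where it rests on a conformational preference. The C9 ketone appears directly.
- Against it: C6 and C7 are created in the rearrangement itself and both depend on a chair transition state and a defined enol-ether geometry. The substrate needs a quaternary C4 bearing that enol ether. The product enolate sits in a ten-membered ring across from an alkene, which invites transannular reactions.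
- Comparison: A1 has no lactone, so after the key step PMB removal, desilylation, oxidation of C12, lactonisation and differentiation of C3 are needed, about six steps against two in the chosen plan. In the chosen plan C6, C7 and C11 are fixed on a small bicycle before the ring is made.

Alternative 2: The cut is C3–C4. The forward key step is a nickel-catalysed reductive ynal cyclisation (Ni(cod)2, N-heterocyclic carbene, Et3SiH): zerovalent nickel couples the C3 aldehyde with alkyne carbon C4 through an oxanickelacycle, and silane cleavage gives A2, the target skeleton with a C3 triethylsilyl ether and the C9 acetate.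
- In its favour: syn addition across the alkyne fixes E-C4=C5 by mechanism, which is equal to or better than the chosen plan on that alkene. The lactone and the C9 acetate are already present, so two steps (desilylation, acetylation) finish the synthesis, equal to the chosen plan. No photochemical or pyrolysis apparatus is needed.
- Against it: a ten-membered ring must be closed by an organometallic step against medium-ring strain, with oligomerisation as the competitor. The C3 stereocentre is made in that step with no clear control element. The open-chain substrate needs the Z-C1=C10 alkene from a separate olefination and carries a β,γ-unsaturated aldehyde that can slip into conjugation. The propargylic lactone oxygen at C6 can ionise on zerovalent nickel.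
- Comparison: the chosen ring expansion is unimolecular and strain-driven and sets C3 on a rigid cage. The alternative is milder and mechanistically cleaner for the E alkene but weaker on ring formation and on C3.

Alternative 3: The cut restores the C4–C9 bond of a decalin. The forward key step is a Wharton (Grob-type) fragmentation: the C9 tertiary alkoxide (NaH or KOtBu) expels the C5 mesylate with cleavage of C4–C9, giving A3, the 9-oxo ten-membered lactone with a C3 TBS ether.
- In its favour: the antiperiplanar fragmentation is stereospecific for E-C4=C5 and the Z-C1=C10 bond comes from a six-membered ring. On alkene geometry it is equal to or better than the chosen plan. The temperature is mild.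
- Against it: strong base meets a lactone whose C11 is the less stable epimer, where the chosen plan is neutral and is the safer one. A fully functionalised decalin is needed (C9 tertiary allylic alcohol, quaternary C4, antiperiplanar C5 mesylate, C3, C6, C7, C11 in place), which is a long sequence from carvone.
- Comparison: A3 has the same oxidation pattern as 17, so the endgame is the same plus a silyl-to-acetate exchange, four steps against two. The step count to the fragmentation substrate would be at least as long as the route to 16.

Key step: step 14

Remarks before the steps
- Numbering: the germacrane numbering of 19 is used for every ring intermediate. α is the face of the six-membered ring that carries H7 and the C6–O bond; β is the face of H6 and the C7–C11 bond.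
- Check of the structures: the target reads (3S,6S,7S,9S,11R), 1(10)Z,4E, and (S)-carvone carries the correct C7.
- Configuration of the precursor: the configuration of the four cyclobutane carbons is not free. The trans lactone locks the six-membered ring as a chair. Only when the cage lies on the α face (C5–C4 axial, C10–C1 equatorial) does the chair 1,4-diyl that keeps this ring a chair place C6 equatorial and the C10 methyl equatorial, which gives 1(10)Z,4E. With the cage on the β face the same analysis puts C6 and the C10 methyl axial and leads to 1(10)E,4Z. The precursor 16 is therefore drawn with C1, C4, C5 and C10 on the α face.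
- Consequence for C3: on the α-face cage a 3S acetate is endo, which addition anti to a cyclobutenyl acetate cannot deliver, and a racemic acetate would give both C3 series. C3 is therefore oxidised and reset on the cage (steps 11 and 12), and the partner is used as the racemic alcohol.
- Assumption: the photocycloaddition prefers the α face of 9, because pyramidalisation of the β-carbon C5 in the lactone-locked half-chair places the forming C5–C4 bond axial, anti to the axial H6.

## Steps

Step 1
Reactants: 1 (S)-carvone
Product: 2 (5S)-5-(3-chloroprop-1-en-2-yl)-2-methylcyclohex-2-en-1-one
Conditions: Ca(OCl)2, solid CO2, CH2Cl2–H2O, 0 °C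
Reagents that add atoms: calcium hypochlorite, [Ca+2].[O-]Cl.[O-]Cl
Why: Ene-type allylic chlorination of the electron-rich 1,1-disubstituted alkene by hypochlorous acid made in the flask; the electron-poor enone alkene should be inert and C7 is not touched.

Step 2
Reactants: 2 allylic chloride
Product: 3 2-[(1S)-4-methyl-5-oxocyclohex-3-en-1-yl]prop-2-enal
Conditions: NMO (3 equiv), NaI (0.1 equiv), MeCN, 50 °C
Reagents that add atoms: 4-methylmorpholine N-oxide, C[N+]1([O-])CCOCC1
Why: Kornblum-type oxidation of an allylic halide by an amine N-oxide (iodide-assisted SN2 at oxygen, then elimination to the aldehyde); the weakly basic amine should not move the exocyclic alkene into the ring.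

Step 3
Reactants: 3 enal
Product: 4 2-[(1S)-4-methyl-5-oxocyclohex-3-en-1-yl]prop-2-enoic acid
Conditions: NaClO2, NaH2PO4, 2-methylbut-2-ene, tBuOH–H2O, 0 °C to rt
Reagents that add atoms: sodium chlorite, [Na+].[O-]Cl=O
Why: Pinnick oxidation; chlorous acid oxidises only the aldehyde and the scavenger removes hypochlorous acid before it can reach the alkenes.

Step 4
Reactants: 4 acrylic acid
Product: 5 (2R)-2-[(1S)-4-methyl-5-oxocyclohex-3-en-1-yl]propanoic acid
Conditions: Ru(OAc)2[(R)-BINAP] (1 mol %), H2 (50 bar), MeOH, 25 °C
Reagents that add atoms: none
Why: Noyori-type carboxylate-directed asymmetric hydrogenation of a 2-substituted acrylic acid; the (R)-BINAP complex of divalent ruthenium should give the R acid as with 2-aryl- and 2-cycloalkylacrylic acids, so C11 is set by the catalyst, and the trisubstituted enone alkene has no directing carboxylate and should remain.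

Step 5
Reactants: 5 saturated acid
Product: 6 methyl (2R)-2-[(1S)-4-methyl-5-oxocyclohex-3-en-1-yl]propanoate
Conditions: MeI, KHCO3, DMF, rt
Reagents that add atoms: iodomethane, CI
Why: SN2 O-alkylation of the carboxylate; bicarbonate is too weak to enolise the ester or the enone, so C11 and C7 are safe.

Step 6
Reactants: 6 methyl ester
Product: 7 methyl (2R)-2-[(1R)-5-acetoxy-4-methylcyclohexa-2,4-dien-1-yl]propanoate
Conditions: isopropenyl acetate (solvent), TsOH·H2O (5 mol %), 95 °C, acetone distilled off
Reagents that add atoms: isopropenyl acetate, CC(=C)OC(C)=O
Why: Acid-catalysed enol acetylation under equilibrating conditions should give the through-conjugated 1-acetoxy-1,3-diene (C9=C10, C5=C6), as with steroidal enone dienol acetates; the simple ester does not enolise and C7 keeps its configuration (its descriptor changes only because the priorities change).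

Step 7
Reactants: 7 dienol acetate
Product: 9 (3R,3aS,7aS)-3,6-dimethyl-3a,4-dihydro-1-benzofuran-2,5(3H,7aH)-dione, via hydroxy enone ester 8 (not isolated)
Conditions: mCPBA (1.05 equiv), CH2Cl2–H2O, 0 °C; then TsOH·H2O (5 mol %), PhMe, 50 °C
Reagents that add atoms: 3-chloroperbenzoic acid, OOC(=O)c1cccc(Cl)c1
Why: Peracid oxidation of a dienol acetate at the terminal C5=C6 bond (vinylogous Rubottom-type γ-hydroxylation) should deliver oxygen anti to the C7 side chain, setting 6S with O trans to C11; acid-catalysed transesterification then closes the trans γ-lactone with retention at C6.

Step 8
Reactants: 10 methylenecyclobutane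
Product: 11 1-methylcyclobut-1-ene
Conditions: KOtBu (0.2 equiv), DMSO, 50 °C; product distilled out
Reagents that add atoms: none
Why: Base-catalysed alkene isomerisation through the allyl anion; the trisubstituted endocyclic isomer is favoured at equilibrium.

Step 9
Reactants: 11 methylcyclobutene
Product: 12 rac-2-methylcyclobut-2-en-1-ol
Conditions: SeO2 (0.3 equiv), tBuOOH (2 equiv), CH2Cl2, 0 °C to rt
Reagents that add atoms: selenium dioxide, O=[Se]=O; tert-butyl hydroperoxide, CC(C)(C)OO (oxygen relayed through selenium)
Why: Riley allylic oxidation (ene reaction, then [2,3]-sigmatropic shift): selenium adds to the CH alkene carbon and hydrogen is taken from the ring CH2 next to the methyl-bearing carbon (CH2 before CH3), so the hydroxyl ends on the ring carbon adjacent to C(Me)= with the alkene restored.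

Step 10
Reactants: 9 enone lactone; 12 racemic methylcyclobutenol
Product: 13 (3RS)-3-hydroxy-9-oxo cage lactone (cis-anti-cis photoadduct on the α face)
Conditions: hν (366 nm, Pyrex), CH2Cl2, −40 °C, alkene partner in fivefold excess
Reagents that add atoms: none
Why: Triplet enone–alkene [2+2] photocycloaddition with a cyclobutene partner, in which one molecule of each component combines and no atom is lost; head-to-tail because the more substituted alkene carbon C4 bonds to the β-carbon C5 and vicinal quaternary centres are avoided, α-face because the C5–C4 bond forms axially and anti to H6 on the lactone-locked ring, and anti arrangement of the two outer rings; both C3 epimers are accepted because step 11 removes that centre.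

Step 11
Reactants: 13 hydroxy cage lactone
Product: 14 3,9-dioxo cage lactone (C3 ketone on the same cage)
Conditions: Dess–Martin periodinane, CH2Cl2, 0 °C to rt
Reagents that add atoms: none
Why: Dess–Martin oxidation of the secondary cyclobutanol under neutral conditions well below the temperature of cycloreversion; the C3 epimers converge.

Step 12
Reactants: 14 diketone cage lactone
Product: 15 (3S)-3-hydroxy-9-oxo cage lactone (endo alcohol)
Conditions: NaBH4 (0.5 equiv), THF–MeOH, −78 °C
Reagents that add atoms: none
Why: Borohydride reduction; the strained cyclobutanone is far more electrophilic than the hindered C9 ketone next to quaternary C10, and hydride should enter from the convex face of the bicyclo[2.2.0]hexanone because the concave face is blocked by H5 and the C10 methyl, which gives the endo 3S alcohol (cis to C5, trans to the C4 methyl).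

Step 13
Reactants: 15 endo cage alcohol
Product: 16 (3S)-3-acetoxy-9-oxo cage lactone (key-step precursor)
Conditions: Ac2O, DMAP (cat.), pyridine, CH2Cl2, 0 °C to rt
Reagents that add atoms: acetic anhydride, CC(=O)OC(C)=O
Why: DMAP-catalysed acylation of a secondary alcohol; nothing else in 15 reacts.

Step 14
Reactants: 16 cage acetate
Product: 17 (1(10)Z,4E,3S,6S,7S,11R)-3-acetoxy-9-oxogermacra-1(10),4-dien-12,6-olide
Conditions: flash vacuum thermolysis, quartz tube 420 °C, 0.01 mbar, contact about 20 ms, trap at −78 °C
Reagents that add atoms: none
Why: Thermal homolysis of the doubly strained central C1–C4 bond gives a cyclohexane-1,4-diyl (C1, C2, C3, C4, C5, C10) that relaxes to a chair and then cleaves C5–C10, a formal retro-[2+2] driven by loss of both four-membered rings and by conjugation of the new C1=C10 bond with C9=O. The closest known reaction type is the thermolysis of enone–cyclobutene photoadducts (tricyclo[4.4.0.0(2,5)]decanones) to cis,trans-cyclodeca-1,5-dienones, the fused form of the bicyclo[2.2.0]hexane to hexa-1,5-diene cycloreversion. The ten-membered ring is not closed by bond formation; it appears by fragmentation of the two shared bonds, a four-carbon ring expansion of the cyclohexanone. No stereocentre is formed, and C3, C6, C7 and C11 are spectators. The two alkene geometries are set in the chair diyl: with C5–C4 axial and C10–C1 equatorial on the lactone-locked ring, the only chair–chair arrangement has C6 equatorial on C5 (anti to C4–C3, hence E-C4=C5) and C9 axial with the methyl equatorial on C10 (hence Z-C1=C10). The step needs scission of C5–C10 and not C2–C3, which the more substituted, carbonyl-flanked bond should secure. It also needs 17 to leave the hot zone before Cope rearrangement, which the high frequency factor of the fragmentation relative to the ordered Cope transition state and the short contact time favour. The acetate and the lactone should survive because ester pyrolysis needs a higher temperature or longer contact and the lactone cannot reach the cyclic syn-elimination geometry.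

Step 15
Reactants: 17 ten-membered enone
Product: 18 (1(10)Z,4E,3S,6S,7S,9S,11R)-3-acetoxy-9-hydroxygermacra-1(10),4-dien-12,6-olide
Conditions: (R)-methyl-CBS oxazaborolidine [(R)-1-methyl-3,3-diphenyltetrahydro-1H,3H-pyrrolo[1,2-c][1,3,2]oxazaborole] (0.5 equiv), catecholborane (2 equiv), PhMe–CH2Cl2, −78 °C
Reagents that add atoms: none
Why: Corey–Bakshi–Shibata reduction; the alkenyl flank (C10) acts as the large group and C8H2 as the small one, so the R catalyst should give the 9S alcohol by 1,2-addition, and catecholborane at −78 °C leaves the lactone, the acetate and the alkenes alone.

Step 16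
Reactants: 18 allylic alcohol
Product: 19 (1(10)Z,4E,3S,6S,7S,9S,11R)-3,9-diacetoxygermacra-1(10),4-dien-12,6-olide (target)
Conditions: Ac2O, DMAP (cat.), pyridine, CH2Cl2, 0 °C
Reagents that add atoms: acetic anhydride, CC(=O)OC(C)=O
Why: DMAP-catalysed acylation under mild, non-ionising conditions; the allylic alcohol is acylated without SN2' or C11 epimerisation.

## Compound list

1 | (S)-carvone, (5S)-2-methyl-5-(prop-1-en-2-yl)cyclohex-2-en-1-one | CC1=CC[C@@H](CC1=O)C(C)=C | starting material
2 | (5S)-5-(3-chloroprop-1-en-2-yl)-2-methylcyclohex-2-en-1-one | CC1=CC[C@@H](CC1=O)C(=C)CCl | intermediate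
3 | 2-[(1S)-4-methyl-5-oxocyclohex-3-en-1-yl]prop-2-enal | CC1=CC[C@@H](CC1=O)C(=C)C=O | intermediate
4 | 2-[(1S)-4-methyl-5-oxocyclohex-3-en-1-yl]prop-2-enoic acid | CC1=CC[C@@H](CC1=O)C(=C)C(O)=O | intermediate
5 | (2R)-2-[(1S)-4-methyl-5-oxocyclohex-3-en-1-yl]propanoic acid | CC1=CC[C@@H](CC1=O)[C@@H](C)C(O)=O | intermediate
6 | methyl (2R)-2-[(1S)-4-methyl-5-oxocyclohex-3-en-1-yl]propanoate | CC1=CC[C@@H](CC1=O)[C@@H](C)C(=O)OC | intermediate
7 | methyl (2R)-2-[(1R)-5-acetoxy-4-methylcyclohexa-2,4-dien-1-yl]propanoate | CC1=C(OC(C)=O)C[C@H](C=C1)[C@@H](C)C(=O)OC | intermediate
8 | methyl (2R)-2-[(1S,2S)-2-hydroxy-4-methyl-5-oxocyclohex-3-en-1-yl]propanoate (not isolated) | CC1=C[C@@H](O)[C@@H](CC1=O)[C@@H](C)C(=O)OC | intermediate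
9 | (3R,3aS,7aS)-3,6-dimethyl-3a,4-dihydro-1-benzofuran-2,5(3H,7aH)-dione (enone lactone) | O=C1C[C@@H]2[C@H](OC(=O)[C@@H]2C)C=C1C | intermediate
10 | methylenecyclobutane | C=C1CCC1 | starting material
11 | 1-methylcyclobut-1-ene | CC1=CCC1 | intermediate
12 | rac-2-methylcyclobut-2-en-1-ol | CC1=CCC1O | intermediate
13 | (3RS)-3-hydroxy-9-oxo cage lactone: cyclobutanes C1–C2–C3–C4 and C1–C4–C5–C10, cis-anti-cis, on the α face of the cyclohexanone, C10 methyl and H5 β, trans 6,12-lactone, 11R (C3 epimers, exo 3R alcohol expected to predominate) | O=C1C[C@@H]2[C@H](OC(=O)[C@@H]2C)[C@H]3[C@]1(C)[C@@H]4CC(O)[C@]34C | intermediate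
14 | 3,9-dioxo cage lactone (same cage, C3 ketone) | O=C1C[C@@H]2[C@H](OC(=O)[C@@H]2C)[C@H]3[C@]1(C)[C@@H]4CC(=O)[C@]34C | intermediate
15 | (3S)-3-hydroxy-9-oxo cage lactone (endo alcohol, cis to C5 and trans to the C4 methyl) | O=C1C[C@@H]2[C@H](OC(=O)[C@@H]2C)[C@H]3[C@]1(C)[C@@H]4C[C@H](O)[C@]34C | intermediate
16 | (3S)-3-acetoxy-9-oxo cage lactone (key-step precursor) | O=C1C[C@@H]2[C@H](OC(=O)[C@@H]2C)[C@H]3[C@]1(C)[C@@H]4C[C@H](OC(C)=O)[C@]34C | intermediate
17 | (1(10)Z,4E,3S,6S,7S,11R)-3-acetoxy-9-oxogermacra-1(10),4-dien-12,6-olide | O=C1C[C@@H]2[C@@H](/C=C(\C)[C@@H](OC(C)=O)C/C=C\1C)OC(=O)[C@@H]2C | intermediate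
18 | (1(10)Z,4E,3S,6S,7S,9S,11R)-3-acetoxy-9-hydroxygermacra-1(10),4-dien-12,6-olide | O[C@H]1C[C@@H]2[C@@H](/C=C(\C)[C@@H](OC(C)=O)C/C=C\1C)OC(=O)[C@@H]2C | intermediate
19 | (1(10)Z,4E,3S,6S,7S,9S,11R)-3,9-diacetoxygermacra-1(10),4-dien-12,6-olide | CC(=O)O[C@H]1C[C@@H]2[C@@H](/C=C(\C)[C@@H](OC(C)=O)C/C=C\1C)OC(=O)[C@@H]2C | target

## Step count and least certain steps

Total: 16 steps. Longest linear sequence: 14 steps (steps 1 to 7 and 10 to 16); the two-step branch (steps 8 and 9) joins at step 10.

Step 14 (key step). Most likely to go wrong: Cope rearrangement of 17 in the hot zone to a divinylcyclohexane, competing scission of C2–C3 in the diyl, and partial loss of acetic acid. All three have barriers within reach at the temperature the cycloreversion needs. Fallback, setting out from 14 and returning at 19: the diketone 14 is submitted to the flash vacuum thermolysis in place of 16, at a lower oven temperature. Its central bond is weakened by the adjacent C3 carbonyl, both new alkenes emerge conjugated, no allylic ester is present, and the same chair argument applies, so it should give the ten-membered 3,9-diketone F1. Reduction of both enone carbonyls with the (R)-methyl-CBS oxazaborolidine and catecholborane, where the alkenyl flank is the large group at C3 as at C9, should give the 3S,9S-diol F2. Diacetylation (Ac2O, DMAP, pyridine) gives 19.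

Step 10. Most likely to go wrong: poor facial selectivity and some head-to-head addition. The 3S enantiomer of racemic 12 can react anti to its hydroxyl on the β face, which gives the cage that leads to the wrong alkene geometries; the small hydroxyl exerts little control and both faces of 9 are flanked only by axial hydrogens. Fallback, setting out from 12 and returning at 13: lipase resolution (CAL-B, vinyl acetate, hexane) should acylate the R alcohol, the enantiomer expected from the usual lipase preference with the methyl-bearing alkene carbon as the large group, giving (R)-2-methylcyclobut-2-en-1-yl acetate F3. Irradiation of 9 with F3 matches anti addition to the acetate with the α face and should give the exo 3R cage acetate F4. Methanolysis (K2CO3, MeOH, 0 °C) then gives 13 as its 3R epimer.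

Step 7. Most likely to go wrong: delivery of oxygen syn to the side chain (cis lactone series) or attack at the enol acetate double bond. The flexible cyclohexadiene offers only a modest facial bias, and the site selectivity rests on the larger coefficient at the diene terminus. Fallback, setting out from 7 and returning at 8 and then 9: the oxidation is worked up without acid and the 6R hydroxy ester F5 is separated. Mitsunobu reaction with 4-nitrobenzoic acid (PPh3, DIAD, THF, 0 °C) inverts it to the 6S 4-nitrobenzoate F6. Methanolysis (K2CO3, MeOH, 0 °C) gives 8, which is lactonised with TsOH as in step 7.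

Step 15. Most likely to go wrong: substrate control overriding the catalyst, that is, peripheral hydride attack on the preferred conformer of the ten-membered ring leading to the 9R alcohol. Fallback, setting out from 17 and returning at 19: Luche reduction (NaBH4, CeCl3·7H2O, MeOH, −78 °C) follows the substrate preference to the 9R alcohol F7. Mitsunobu reaction with acetic acid (PPh3, DIAD, AcOH, toluene, 0 °C) then installs the acetate with inversion and gives 19 directly.

## Further compounds

F1 | step 14 | (1(10)Z,4E,6S,7S,11R)-3,9-dioxogermacra-1(10),4-dien-12,6-olide | O=C1C[C@@H]2[C@@H](/C=C(\C)C(=O)C/C=C\1C)OC(=O)[C@@H]2C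
F2 | step 14 | (1(10)Z,4E,3S,6S,7S,9S,11R)-3,9-dihydroxygermacra-1(10),4-dien-12,6-olide | O[C@H]1C[C@@H]2[C@@H](/C=C(\C)[C@@H](O)C/C=C\1C)OC(=O)[C@@H]2C
F3 | step 10 | (R)-2-methylcyclobut-2-en-1-yl acetate | CC1=CC[C@H]1OC(C)=O
F4 | step 10 | (3R)-3-acetoxy-9-oxo cage lactone (exo acetate on the α-face cage) | O=C1C[C@@H]2[C@H](OC(=O)[C@@H]2C)[C@H]3[C@]1(C)[C@@H]4C[C@@H](OC(C)=O)[C@]34C
F5 | step 7 | methyl (2R)-2-[(1S,2R)-2-hydroxy-4-methyl-5-oxocyclohex-3-en-1-yl]propanoate | CC1=C[C@H](O)[C@@H](CC1=O)[C@@H](C)C(=O)OC
F6 | step 7 | (1S,6S)-6-[(2R)-1-methoxy-1-oxopropan-2-yl]-3-methyl-4-oxocyclohex-2-en-1-yl 4-nitrobenzoate | CC1=C[C@@H](OC(=O)c2ccc(cc2)[N+]([O-])=O)[C@@H](CC1=O)[C@@H](C)C(=O)OC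
F7 | step 15 | (1(10)Z,4E,3S,6S,7S,9R,11R)-3-acetoxy-9-hydroxygermacra-1(10),4-dien-12,6-olide | O[C@@H]1C[C@@H]2[C@@H](/C=C(\C)[C@@H](OC(C)=O)C/C=C\1C)OC(=O)[C@@H]2C
A1 | alternative 1 | (1(10)Z,4E)-ten-membered C9 enone with C6 4-methoxybenzyl ether, C3 TBS ether and a (2R)-1-(tert-butyldimethylsilyloxy)propan-2-yl arm on C7 | O=C1C[C@@H]([C@@H](C)CO[Si](C)(C)C(C)(C)C)[C@@H](/C=C(\C)[C@@H](O[Si](C)(C)C(C)(C)C)C/C=C\1C)OCc2ccc(OC)cc2
A2 | alternative 2 | (1(10)Z,4E)-9-acetoxy-3-(triethylsilyloxy)germacra-1(10),4-dien-12,6-olide | CC(=O)O[C@H]1C[C@@H]2[C@@H](/C=C(\C)[C@@H](O[Si](CC)(CC)CC)C/C=C\1C)OC(=O)[C@@H]2C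
A3 | alternative 3 | (1(10)Z,4E)-3-(tert-butyldimethylsilyloxy)-9-oxogermacra-1(10),4-dien-12,6-olide | O=C1C[C@@H]2[C@@H](/C=C(\C)[C@@H](O[Si](C)(C)C(C)(C)C)C/C=C\1C)OC(=O)[C@@H]2C
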